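**Retrosynthetic overview**
1. The strategy rests on the only ring, a benzene with the side-chain CH2 on C1, H on C2, OH on C3, H on C4, OMe on C5 and OH on C6. C3 and C6 are para oxygens and the bulkiest group (C1) sits ortho to C6–OH, which is the pattern produced when a chromium alkenylcarbene, a terminal alkyne and CO combine.
2. Late redox disconnection: hydroquinone ⇐ 2-methoxy-6-alkyl-1,4-benzoquinone ⇐ the C3 methyl ether (a para-methoxyphenol), so the C3 oxygen arrives masked as OMe.
3. Ring-forming disconnection (one ring, made once): cutting C2–C3, C1–C6 and C5–C6 gives (R)-pentadec-1-yn-4-yl acetate, the (E)-2-methoxyvinyl(methoxy)carbene complex of Cr(CO)5 and one of its own CO ligands.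
4. Alkyne branch: (R)-epichlorohydrin supplies the stereocentre, a decyl Grignard reagent and an acetylide are attached to its two CH2 termini, and the alcohol is then acetylated.
5. Carbene branch: Cr(CO)6 and lithiated trimethylsilylacetylene are joined and O-methylated, then methoxide-catalysed desilylation and conjugate addition of methanol follow in one flask.

Key step: step 6

Remark: in the SMILES strings the CO ligands are drawn as Cr=C=O and the η6 bond of the arene–Cr(CO)3 complex is drawn as a dot. The ring numbering C1–C6 of line 1 is used throughout.

**Step 1**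
Reactants: 1 (R)-epichlorohydrin; 2 decylmagnesium bromide (n-C10H21MgBr)
Product: 3 (R)-1-chlorotridecan-2-ol
Conditions: CuI (10 mol %), THF, −40 → 0 °C; aq NH4Cl
Reagents that add atoms: none
Why: Copper-catalysed Grignard opening of a terminal epoxide occurs by SN2 attack at the unsubstituted ring carbon faster than any displacement of chloride, so no bond to the stereocentre is broken and the (R) configuration bought with 1 is carried unchanged into 3.

**Step 2**
Reactants: 3 (R)-1-chlorotridecan-2-ol; 4 lithium acetylide–ethylenediamine complex (LiC≡CH·H2NCH2CH2NH2)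
Product: 6 (R)-pentadec-1-yn-4-ol, via (R)-2-undecyloxirane 5 (not isolated)
Conditions: 4 (3 equiv), DMSO/THF, 0 °C → rt; H2O
Reagents that add atoms: none
Why: One equivalent of the acetylide acts as base and the resulting chloro-alkoxide closes to epoxide 5 (intramolecular Williamson reaction at CH2Cl), which a further equivalent opens by SN2 attack at its CH2 terminus (acetylide opening of a terminal epoxide), both events leaving the C–O bond of the stereocentre intact so that 6 is (R).

**Step 3**
Reactants: 6 (R)-pentadec-1-yn-4-ol
Product: 7 (R)-pentadec-1-yn-4-yl acetate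
Conditions: Ac2O, pyridine, DMAP (cat.), CH2Cl2, 0 °C → rt
Reagents that add atoms: acetic anhydride, CC(=O)OC(C)=O
Why: DMAP-catalysed acylation takes place at oxygen without touching the C–O bond, so the configuration is retained, and the terminal alkyne is inert to these conditions.

**Step 4**
Reactants: 8 trimethylsilylacetylene; 9 Cr(CO)6
Product: 12 pentacarbonyl[1-methoxy-3-(trimethylsilyl)prop-2-yn-1-ylidene]chromium, via lithium (trimethylsilyl)acetylide 10 (not isolated), via lithium acylpentacarbonylchromate 11 (not isolated)
Conditions: n-BuLi, Et2O, −78 °C; Cr(CO)6, −78 → 0 °C; MeOTf, −30 → 0 °C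
Reagents that add atoms: methyl trifluoromethanesulfonate, COS(=O)(=O)C(F)(F)F
Why: This is the Fischer carbene synthesis, in which acetylide 10 adds to the carbon of one CO ligand of 9 to give acylate 11, whose oxygen is alkylated by the hard methylating agent MeOTf, the silyl cap keeping the alkyne terminus free of an acidic proton during both operations.

**Step 5**
Reactants: 12 pentacarbonyl[1-methoxy-3-(trimethylsilyl)prop-2-yn-1-ylidene]chromium
Product: 14 pentacarbonyl[(E)-1,3-dimethoxyprop-2-en-1-ylidene]chromium, via ethynyl(methoxy)carbene complex 13 (not isolated)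
Conditions: MeOH (5 equiv), NaOMe (10 mol %), THF, −20 → 0 °C, argon
Reagents that add atoms: methanol, CO
Why: Methoxide first cleaves the C–Si bond of the strongly acceptor-activated alkynylsilane (base-catalysed methanolysis) and methanol then adds to the terminal carbon of ethynylcarbene 13 in the known Michael addition of alcohols to alkynyl Fischer carbene complexes, attack at the carbene carbon being degenerate because methoxy only replaces methoxy, and the push-pull double bond being expected to settle as the less crowded E isomer although its geometry is erased in step 6.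

**Step 6**
Reactants: 7 (R)-pentadec-1-yn-4-yl acetate; 14 pentacarbonyl[(E)-1,3-dimethoxyprop-2-en-1-ylidene]chromium
Product: 16 (R)-1-(2-hydroxy-3,5-dimethoxyphenyl)tridecan-2-yl acetate, via arene-Cr(CO)3 complex 15 (not isolated)
Conditions: 14 (1.3 equiv), THF (0.5 M), 50 °C, argon; then air, Et2O, rt
Reagents that add atoms: none
Why: Heating expels one CO from 14, alkyne 7 binds and inserts into the Cr=C bond to give a chromium vinylcarbene, a CO ligand migrates onto the new carbene carbon to give a metal-bound dienylketene, and this closes and enolises to the phenol, first held as its Cr(CO)3 complex 15 and then released by air. The reaction type is the Dötz benzannulation of an alkenyl(alkoxy)carbene complex of zerovalent chromium with a terminal alkyne, a class that also includes alkenylcarbenes carrying a β-oxygen substituent made by O–H addition to alkynylcarbenes. The benzene ring is closed in a [3+2+1] sense, C2–C3 forming in the insertion, C1–C6 in the CO migration and C5–C6 in the final 6π electrocyclisation of the dienylketene, so that the carbene carbon becomes C3–OMe, the two vinyl carbons C4–H and C5–OMe, the CO carbon C6–OH and the alkyne carbons C1 and C2. No stereocentre is formed, and the acetoxy-bearing carbon of 7, insulated from the alkyne by a CH2 group, keeps its (R) configuration under these neutral conditions. Regioselective insertion is required and is steric in origin: the unsubstituted alkyne carbon bonds to the old carbene carbon because this keeps the CH2CH(OAc)C11H23 group out of the vinylcarbene position that is pressed against a CO ligand, so the chain ends on C1 next to C6–OH. Selectivity for six- over five-membered ring closure (closure without CO uptake, which strong donors favour) is also required and is served by chromium as the metal, a weakly coordinating solvent, high concentration and moderate temperature, methoxy being a far weaker donor than the amino groups known to cause that diversion.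

**Step 7**
Reactants: 16 (R)-1-(2-hydroxy-3,5-dimethoxyphenyl)tridecan-2-yl acetate
Product: 17 (R)-1-(5-methoxy-3,6-dioxocyclohexa-1,4-dien-1-yl)tridecan-2-yl acetate
Conditions: (NH4)2Ce(NO3)6 (2.2 equiv), MeCN/H2O, 0 °C
Reagents that add atoms: water, O
Why: Tetravalent cerium removes two electrons from the para-methoxyphenol, water adds to the resulting oxocarbenium carbon C3 and methanol is expelled (oxidative demethylation to a para-quinone), while the C5 methoxy group ends as a vinylogous ester and the acetate and its stereocentre are untouched in the short cold exposure.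

**Step 8**
Reactants: 17 (R)-1-(5-methoxy-3,6-dioxocyclohexa-1,4-dien-1-yl)tridecan-2-yl acetate
Product: 18 (R)-1-(2,5-dihydroxy-3-methoxyphenyl)tridecan-2-yl acetate (target)
Conditions: Na2S2O4, EtOAc/H2O, rt, argon
Reagents that add atoms: none
Why: Dithionite reduction of a 1,4-benzoquinone to the hydroquinone is fast in a two-phase system at near-neutral pH, which spares the acetate, gives no opportunity for acetyl migration to the C6 hydroxyl and leaves the (R) centre as set in 1.

**Compound list**
1 | (R)-epichlorohydrin [(R)-2-(chloromethyl)oxirane] | ClC[C@H]1CO1 | starting material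
2 | decylmagnesium bromide | CCCCCCCCCC[Mg]Br | starting material
3 | (R)-1-chlorotridecan-2-ol | CCCCCCCCCCC[C@H](CCl)O | intermediate
4 | lithium acetylide–ethylenediamine complex | [Li]C#C.NCCN | starting material
5 | (R)-2-undecyloxirane | CCCCCCCCCCC[C@@H]1CO1 | intermediate
6 | (R)-pentadec-1-yn-4-ol | CCCCCCCCCCC[C@H](CC#C)O | intermediate
7 | (R)-pentadec-1-yn-4-yl acetate | CCCCCCCCCCC[C@H](CC#C)OC(C)=O | intermediate
8 | trimethylsilylacetylene | C[Si](C)(C)C#C | starting material
9 | hexacarbonylchromium, Cr(CO)6 | O=C=[Cr](=C=O)(=C=O)(=C=O)(=C=O)=C=O | starting material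
10 | lithium (trimethylsilyl)acetylide | C[Si](C)(C)C#C[Li] | intermediate
11 | lithium pentacarbonyl[3-(trimethylsilyl)prop-2-ynoyl]chromate | [Li+].C[Si](C)(C)C#CC([O-])=[Cr](=C=O)(=C=O)(=C=O)(=C=O)=C=O | intermediate
12 | pentacarbonyl[1-methoxy-3-(trimethylsilyl)prop-2-yn-1-ylidene]chromium | COC(C#C[Si](C)(C)C)=[Cr](=C=O)(=C=O)(=C=O)(=C=O)=C=O | intermediate
13 | pentacarbonyl(1-methoxyprop-2-yn-1-ylidene)chromium | COC(C#C)=[Cr](=C=O)(=C=O)(=C=O)(=C=O)=C=O | intermediate
14 | pentacarbonyl[(E)-1,3-dimethoxyprop-2-en-1-ylidene]chromium | CO/C=C/C(OC)=[Cr](=C=O)(=C=O)(=C=O)(=C=O)=C=O | intermediate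
15 | tricarbonyl{η6-[(R)-1-(2-hydroxy-3,5-dimethoxyphenyl)tridecan-2-yl acetate]}chromium | CCCCCCCCCCC[C@H](Cc1cc(OC)cc(OC)c1O)OC(C)=O.O=C=[Cr](=C=O)=C=O | intermediate
16 | (R)-1-(2-hydroxy-3,5-dimethoxyphenyl)tridecan-2-yl acetate | CCCCCCCCCCC[C@H](Cc1cc(OC)cc(OC)c1O)OC(C)=O | intermediate
17 | (R)-1-(5-methoxy-3,6-dioxocyclohexa-1,4-dien-1-yl)tridecan-2-yl acetate | CCCCCCCCCCC[C@H](CC1=CC(=O)C=C(OC)C1=O)OC(C)=O | intermediate
18 | (R)-1-(2,5-dihydroxy-3-methoxyphenyl)tridecan-2-yl acetate | CCCCCCCCCCC[C@H](Cc1cc(O)cc(OC)c1O)OC(C)=O | target

**Step count**
Total step count: 8.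
Longest linear sequence: 6 (steps 1, 2, 3, 6, 7, 8). Steps 4 and 5 form the second branch, which joins in step 6.

**Steps most likely to fail**

**Step 6.**
- What may go wrong: the donor methoxy group may make the metal hold its CO ligands more tightly and slow the opening CO loss. The vinylcarbene may close to a five-membered ring before CO migrates. The terminal alkyne may oligomerise on the metal.
- Fallback: the ring is bought instead of built. It sets out from 3 and comes back to the route at 17.
- Epoxide: chlorohydrin 3 is closed with powdered NaOH in Et2O, and epoxide 5 is now isolated.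
- Aryl partner: 2-methoxyphenol is protected with MOMCl and i-Pr2NEt as 1-methoxy-2-(methoxymethoxy)benzene F1. n-BuLi in THF at 0 °C lithiates this ortho to the acetal oxygen (directed ortho-metalation) to give [3-methoxy-2-(methoxymethoxy)phenyl]lithium F2.
- Coupling: in the presence of BF3·OEt2 at −78 °C this aryllithium opens 5 at its CH2 terminus, giving (R)-1-[3-methoxy-2-(methoxymethoxy)phenyl]tridecan-2-ol F3 with the stereocentre untouched.
- Acetylation and deprotection: Ac2O, pyridine and DMAP give (R)-1-[3-methoxy-2-(methoxymethoxy)phenyl]tridecan-2-yl acetate F4. NaHSO4 on silica in moist CH2Cl2 removes the phenolic acetal to give (R)-1-(2-hydroxy-3-methoxyphenyl)tridecan-2-yl acetate F5.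
- Oxidation: Teuber oxidation with ON(SO3K)2 in phosphate-buffered aqueous acetone places oxygen on the free para position C3 and delivers quinone 17.

**Step 5.**
- What may go wrong: after desilylation the unsubstituted ethynylcarbene may oligomerise. A second conjugate addition of methanol may follow the first. Methoxide may degrade the metal–carbene unit.
- Fallback: the methoxyvinyl unit is brought in as an acyl chloride and joined to a chromium dianion, so no alkynylcarbene is needed. It sets out from 9, comes back at 14, and also bypasses step 4.
- Acyl chloride: commercial methyl (E)-3-methoxyacrylate is saponified with NaOH to sodium (E)-3-methoxyacrylate F6. SOCl2 in Et2O turns this into (E)-3-methoxyacryloyl chloride F7.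
- Chromium partner: compound 9 is reduced with sodium naphthalenide (NaC10H8) in THF at −78 °C to disodium pentacarbonylchromate F8.
- Joining and methylation: acylation of the dianion with the acid chloride at −78 °C gives sodium pentacarbonyl[(E)-3-methoxyacryloyl]chromate F9. O-methylation with MeOTf gives 14 with the E geometry already in place.

**Step 2.**
- What may go wrong: the lipophilic C13 substrate may dissolve poorly in the DMSO medium, so that ring closure and opening stall. The strongly basic mixture may also move the triple bond away from the chain terminus.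
- Ranking note: step 4 is ranked lower because it follows the standard Fischer sequence and is covered by the fallback for step 5.
- Fallback: a silyl-capped acetylide is used under Lewis acid activation, in separate operations. It sets out from 3 and comes back at 6.
- Sequence: chlorohydrin 3 is closed with NaOH in Et2O and 5 is isolated. Acetylide 10, made from 8 and n-BuLi, is combined with BF3·OEt2 in THF at −78 °C and opens 5 at its CH2 terminus to give (R)-1-(trimethylsilyl)pentadec-1-yn-4-ol F10. K2CO3 in MeOH then removes silicon to give 6.

**Further compounds**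
F1 | step 6 | 1-methoxy-2-(methoxymethoxy)benzene | COCOc1ccccc1OC
F2 | step 6 | [3-methoxy-2-(methoxymethoxy)phenyl]lithium | [Li]c1cccc(OC)c1OCOC
F3 | step 6 | (R)-1-[3-methoxy-2-(methoxymethoxy)phenyl]tridecan-2-ol | CCCCCCCCCCC[C@H](Cc1cccc(OC)c1OCOC)O
F4 | step 6 | (R)-1-[3-methoxy-2-(methoxymethoxy)phenyl]tridecan-2-yl acetate | CCCCCCCCCCC[C@H](Cc1cccc(OC)c1OCOC)OC(C)=O
F5 | step 6 | (R)-1-(2-hydroxy-3-methoxyphenyl)tridecan-2-yl acetate | CCCCCCCCCCC[C@H](Cc1cccc(OC)c1O)OC(C)=O
F6 | step 5 | sodium (E)-3-methoxyacrylate | [Na+].CO/C=C/C(=O)[O-]
F7 | step 5 | (E)-3-methoxyacryloyl chloride | CO/C=C/C(=O)Cl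
F8 | step 5 | disodium pentacarbonylchromate, Na2Cr(CO)5 | [Na+].[Na+].O=C=[Cr-2](=C=O)(=C=O)(=C=O)=C=O
F9 | step 5 | sodium pentacarbonyl[(E)-3-methoxyacryloyl]chromate | [Na+].CO/C=C/C([O-])=[Cr](=C=O)(=C=O)(=C=O)(=C=O)=C=O
F10 | step 2 | (R)-1-(trimethylsilyl)pentadec-1-yn-4-ol | CCCCCCCCCCC[C@H](CC#C[Si](C)(C)C)O
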